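Readings and results are calculated with constants of no real substance, noise included.

Per second and per mol/L of second substrate: that is the unit in which the two earlier runs can be set side by side.

| setting | zeta | eta | flask |
|---|---|---|---|
| starting material | 20 mM | 20 mM | 20 mM |
| second substrate | 3.4 equiv | 7.5 equiv | 5.00 equiv |
| solid reagent | 0.90 equiv | 0.90 equiv | 0.900 equiv |
| remark | run made earlier | run made earlier |  |
| time |  |  | 25 min |

| run | time / min | starting material / % | cross product / % | target / % |
|---|---|---|---|---|
| zeta | 4.00 | 85 | 12 | 0 |
| zeta | 10.0 | 70 | 30 | 0 |
| zeta | 20.0 | 48 | 50 | 2 |
| zeta | 30.0 | 37 | 62 | 3 |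
| eta | 8.00 | 56 | 46 | 0 |
| eta | 15.0 | 28 | 68 | 0 |
| eta | 25.0 | 11 | 83 | 3 |
| eta | 30.0 | 10 | 87 | 3 |

(each reading ± 1.5 percentage points)

- the largest share of what was charged as starting material, at 25 min belongs to (target / starting material / cross product)
- the largest share itself, whichever of these holds it, in percent of the starting material charged

- solid, in amounts per volume of the solution: solid reagent
- at the start none of the solid reagent is in solution

**What does the balance of starting material show?** In the zeta run at 20.0 min, starting material, cross product and target add up to 100%. Cross product carries nearly all of the loss, and I take it to use one second substrate each.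

**So what do you carry?** I divide the fall of ln c(starting material) by the time and by the mean c(second substrate). The zeta run gives 0.00971 L mol⁻¹ s⁻¹. The eta run at 15.0 min gives 0.00988 L mol⁻¹ s⁻¹. Their mean, 0.00979 L mol⁻¹ s⁻¹, read from these scattered readings, is my loss constant, the pseudo-first-order constant per unit of mean c(second substrate).

**And this flask?** With c(second substrate) held at its full charge, my reckoning leaves 23.0% of the starting material. Correcting the mean c(second substrate) for that use gives 25.8%. Taking target at the 3% read in the eta run, my estimate for cross product is 71.2%.

**But the solid reagent is charged below the starting material. Does it cap this?** Suppose each lost starting material drew one unit of it. The reckoned loss of 74.2% of the starting material still stays under the 0.900 equiv charged.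

The forecast says cross product at 71%, range 66% to 76%, holding that “the reaction is first order in second substrate”. My figure matches it, from the same readings, so it is no check.

    starting material + coupling partner → target (k = 0.0340 L mol⁻¹ s⁻¹)
    second substrate + coupling partner → second product (k = 0.00610 L mol⁻¹ s⁻¹)
    starting material + second substrate → cross product (k = 0.00910 L mol⁻¹ s⁻¹)
    solid reagent ⇌ coupling partner, rate k4*(cs4 - [coupling partner]) while solid is left; crystals form when [coupling partner] > cs4 (solubility = 6.40 mM, k = 2.40 × 10⁻⁴ s⁻¹)
    starting material → decomposition product (k = 1.30 × 10⁻⁶ s⁻¹)

The flask gives cross product at 70.5%, with the solid reagent still at 88.6% of its own charge at 25.0 min. For the neighbour flask charged with 2.00 equiv of second substrate, of which 80% is left at 25.0 min, the loss constant gives 58.9% starting material. That neighbour flask stands at 59.1% starting material, more than its 38.0% cross product.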